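The route rests on closing the ten-membered carbocycle last, at C7–C8 (germacrane numbering), by an intramolecular Nozaki–Hiyama–Kishi allylation. It exploits the α-methylene-γ-lactone ring: in a 3-(bromomethyl)butenolide the atoms C13–C11=C7 are a latent allylmetal whose γ-carbon is C7, so one operation forms the C7–C8 bond, the (1(10)Z,4E)-cyclodecadiene ring, the C7 and C8 stereocentres and the exocyclic C11=C13 methylene. The precursor is an open-chain (E,Z)-dienyl α-silyloxy aldehyde bearing that butenolide, with C6 and C9 already set. It is assembled from a glycerate-derived methyl ketone by Z-selective Wittig reaction, alkyne carboalumination, asymmetric vinylation and ring-closing metathesis.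

Key step: step 14

Remark: skeleton atoms are referred to by germacrane numbering (C6 lactone carbinol, C7 ring fusion, C8 acetoxy carbon, C9 angeloyloxy carbon, C12 lactone carbonyl, C11=C13 methylene); bicyclic names use cyclodeca[b]furan numbering; TBS = tert-butyldimethylsilyl.
Remark: the descriptor of C3a changes from R (in 20) to S (in 21, 22, 25) only because acylation of O8 changes the priority order; the geometry is the same.
Remark: (−)-MIB is assumed to direct vinyl transfer to the Si face of enal 12, as it does in other organozinc additions to aldehydes.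

Step 1
Reactants: 1 methyl (4S)-2,2-dimethyl-1,3-dioxolane-4-carboxylate
Product: 2 (4S)-N-methoxy-N,2,2-trimethyl-1,3-dioxolane-4-carboxamide
Conditions: MeNH(OMe)·HCl, i-PrMgCl, THF, −20 °C
Reagents that add atoms: N,O-dimethylhydroxylamine hydrochloride, CNOC.Cl
Why: Weinreb amide formation by attack of the in situ magnesium amide on the ester, at a temperature where the α-alkoxy stereocentre is not enolised.

Step 2
Reactants: 2 (4S)-N-methoxy-N,2,2-trimethyl-1,3-dioxolane-4-carboxamide
Product: 3 1-[(4S)-2,2-dimethyl-1,3-dioxolan-4-yl]ethan-1-one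
Conditions: MeMgBr, THF, 0 °C; aq. NH4Cl
Reagents that add atoms: methylmagnesium bromide, C[Mg]Br
Why: Grignard addition to a Weinreb amide stops at the ketone because the chelated tetrahedral intermediate survives until work-up, and C9 is carried unchanged.

Step 3
Reactants: 4 5-iodopent-1-yne
Product: 5 (pent-4-yn-1-yl)triphenylphosphonium iodide
Conditions: PPh3, MeCN, reflux
Reagents that add atoms: triphenylphosphine, c1ccc(cc1)P(c1ccccc1)c1ccccc1
Why: SN2 quaternisation of triphenylphosphine by a primary iodide.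

Step 4
Reactants: 5 (pent-4-yn-1-yl)triphenylphosphonium iodide; 3 1-[(4S)-2,2-dimethyl-1,3-dioxolan-4-yl]ethan-1-one
Product: 7 (4R)-4-[(2Z)-hept-2-en-6-yn-2-yl]-2,2-dimethyl-1,3-dioxolane, via phosphonium ylide 6 (not isolated)
Conditions: NaN(SiMe3)2 (1.0 equiv), THF, −78 °C; then 3, −78 °C → rt
Reagents that add atoms: none
Why: Wittig olefination, relying on the known Z-selectivity of non-stabilised ylides with α-alkoxy ketones (new chain cis to the oxygenated carbon) to set the 1(10)Z alkene; the amide base is too weak to deprotonate the alkyne and the low temperature limits enolisation at C9.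

Step 5
Reactants: 7 (4R)-4-[(2Z)-hept-2-en-6-yn-2-yl]-2,2-dimethyl-1,3-dioxolane
Product: 8 (2R,3Z)-3-methyloct-3-en-7-yne-1,2-diol
Conditions: AcOH/H2O/THF (3:1:1), 40 °C
Reagents that add atoms: none
Why: Acid-catalysed acetonide hydrolysis under conditions too mild to ionise the secondary allylic C–O bond.

Step 6
Reactants: 8 (2R,3Z)-3-methyloct-3-en-7-yne-1,2-diol
Product: 9 (2R,3Z)-1,2-bis(tert-butyldimethylsilyloxy)-3-methyloct-3-en-7-yne
Conditions: TBSCl, imidazole, DMF, rt → 40 °C
Reagents that add atoms: tert-butyldimethylsilyl chloride, CC(C)(C)[Si](C)(C)Cl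
Why: Silyl ether formation on both hydroxyl groups, which makes the diol inert to Me3Al and gives a primary/secondary pair that can be told apart later.

Step 7
Reactants: 9 (2R,3Z)-1,2-bis(tert-butyldimethylsilyloxy)-3-methyloct-3-en-7-yne
Product: 11 (2E,6Z,8R)-8,9-bis(tert-butyldimethylsilyloxy)-3,7-dimethylnona-2,6-dien-1-ol, via alkenylalane 10 (not isolated)
Conditions: Me3Al, Cp2ZrCl2 (0.2 equiv), CH2Cl2, 0 °C → rt; then (CH2O)n, rt; aq. work-up
Reagents that add atoms: trimethylaluminium, C[Al](C)C; paraformaldehyde (as formaldehyde), C=O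
Why: Negishi carboalumination adds Me and Al syn across the terminal alkyne with Me on the internal carbon, and trapping of the alkenylalane by formaldehyde with retention fixes the 4E alkene.

Step 8
Reactants: 11 (2E,6Z,8R)-8,9-bis(tert-butyldimethylsilyloxy)-3,7-dimethylnona-2,6-dien-1-ol
Product: 12 (2E,6Z,8R)-8,9-bis(tert-butyldimethylsilyloxy)-3,7-dimethylnona-2,6-dienal
Conditions: MnO2 (activated, excess), CH2Cl2, rt
Reagents that add atoms: none
Why: Chemoselective MnO2 oxidation of a primary allylic alcohol to the E-enal without double-bond isomerisation.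

Step 9
Reactants: 12 (2E,6Z,8R)-8,9-bis(tert-butyldimethylsilyloxy)-3,7-dimethylnona-2,6-dienal
Product: 13 (3S,4E,8Z,10R)-10,11-bis(tert-butyldimethylsilyloxy)-5,9-dimethylundeca-1,4,8-trien-3-ol
Conditions: Zn(CH=CH2)2 (preformed, salt-free), (−)-MIB (5 mol %), toluene/hexanes, −20 → 0 °C; aq. NH4Cl
Reagents that add atoms: divinylzinc, C=C[Zn]C=C
Why: Amino-alcohol-catalysed enantioselective 1,2-addition of a vinylzinc reagent to the aldehyde, in which the (−)-MIB–zinc complex delivers the vinyl group to the Si face and sets C6 (3S in 13).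

Step 10
Reactants: 13 (3S,4E,8Z,10R)-10,11-bis(tert-butyldimethylsilyloxy)-5,9-dimethylundeca-1,4,8-trien-3-ol; 14 2-(bromomethyl)prop-2-enoic acid
Product: 15 (3S,4E,8Z,10R)-10,11-bis(tert-butyldimethylsilyloxy)-5,9-dimethylundeca-1,4,8-trien-3-yl 2-(bromomethyl)prop-2-enoate
Conditions: DCC, DMAP (5 mol %), CH2Cl2, 0 °C
Reagents that add atoms: none
Why: Steglich esterification of the secondary alcohol with retention at C6, run cold with catalytic DMAP so that the allylic bromide of 14 is not displaced.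

Step 11
Reactants: 15 (3S,4E,8Z,10R)-10,11-bis(tert-butyldimethylsilyloxy)-5,9-dimethylundeca-1,4,8-trien-3-yl 2-(bromomethyl)prop-2-enoate
Product: 16 (5R)-3-(bromomethyl)-5-[(1E,5Z,7R)-7,8-bis(tert-butyldimethylsilyloxy)-2,6-dimethylocta-1,5-dien-1-yl]furan-2(5H)-one
Conditions: second-generation Hoveyda–Grubbs catalyst RuCl2(H2IMes)(=CH–C6H4-2-O-i-Pr) (5–10 mol %), toluene, 80 °C
Reagents that add atoms: none
Why: Ring-closing metathesis between the terminal vinyl group and the 1,1-disubstituted acrylate closes the butenolide with loss of ethylene, while the two trisubstituted alkenes cannot compete (closure onto them would need a three-membered ring or a ring holding an E-alkene) and C6 is untouched.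

Step 12
Reactants: 16 (5R)-3-(bromomethyl)-5-[(1E,5Z,7R)-7,8-bis(tert-butyldimethylsilyloxy)-2,6-dimethylocta-1,5-dien-1-yl]furan-2(5H)-one
Product: 17 (5R)-3-(bromomethyl)-5-[(1E,5Z,7R)-7-(tert-butyldimethylsilyloxy)-8-hydroxy-2,6-dimethylocta-1,5-dien-1-yl]furan-2(5H)-one
Conditions: camphorsulfonic acid (0.2 equiv), MeOH/CH2Cl2 (1:1), 0 °C
Reagents that add atoms: none
Why: Selective acid-catalysed methanolysis of the less hindered primary silyl ether, under non-nucleophilic acidic conditions that leave the secondary silyl ether, the allylic bromide and the butenolide intact.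

Step 13
Reactants: 17 (5R)-3-(bromomethyl)-5-[(1E,5Z,7R)-7-(tert-butyldimethylsilyloxy)-8-hydroxy-2,6-dimethylocta-1,5-dien-1-yl]furan-2(5H)-one
Product: 18 (5R)-3-(bromomethyl)-5-[(1E,5Z,7R)-7-(tert-butyldimethylsilyloxy)-2,6-dimethyl-8-oxoocta-1,5-dien-1-yl]furan-2(5H)-one
Conditions: Dess–Martin periodinane, NaHCO3, CH2Cl2, 0 °C → rt; used crude
Reagents that add atoms: none
Why: Dess–Martin oxidation under buffered, base-free conditions gives the α-silyloxy β,γ-unsaturated aldehyde without epimerising C9 or moving the Z-alkene into conjugation.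

Step 14
Reactants: 18 (5R)-3-(bromomethyl)-5-[(1E,5Z,7R)-7-(tert-butyldimethylsilyloxy)-2,6-dimethyl-8-oxoocta-1,5-dien-1-yl]furan-2(5H)-one
Product: 20 (3aR,4R,5R,6Z,10E,11aR)-5-(tert-butyldimethylsilyloxy)-4-hydroxy-6,10-dimethyl-3-methylidene-3a,4,5,8,9,11a-hexahydrocyclodeca[b]furan-2(3H)-one, via allylchromium species 19 (not isolated)
Conditions: CrCl2 (10 equiv), THF, rt, 18 added by syringe pump over 12 h (final 2 mM); aq. NH4Cl
Reagents that add atoms: none
Why: Two equivalents of CrCl2 (divalent chromium) reduce the allylic C–Br bond to the σ-allyl trivalent chromium species 19, whose γ-carbon (the butenolide β-carbon, C7) adds to the C8 aldehyde through a closed six-membered Zimmerman–Traxler transition state while the C7=C11 double bond shifts to C11=C13 and unveils the α-methylene lactone (intramolecular Nozaki–Hiyama–Kishi allylation, SE2'). The closest known reaction types are the chromium-, zinc- or indium-mediated Barbier coupling of 3-(bromomethyl)furan-2(5H)-ones with aldehydes and the chromium-mediated closure of medium rings from allylic halide aldehydes. The ten-membered carbocycle closes in a 10-exo-trig mode at the aldehyde carbon, and the lactone, already present, becomes trans-fused. C7 is set by attack on the butenolide face anti to the C6 dienyl substituent; C8 is set by the chair transition state with C9 equatorial and H7 anti to H8, the sense expected for an allylchromium whose γ-substituent is locked trans to the CH2Cr group. The step needs ring closure to outrun oligomerisation, which slow addition at high dilution secures, and γ- over α-attack, which is the normal regiochemistry of allylchromium reagents. It also needs the C8 face just described although an open-chain α-silyloxy aldehyde would prefer the opposite (Felkin) face; here the tether holds C10 gauche to the forming bond, so the bulky C9 silyloxy group can still lie anti to it, and this remains the least certain element.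

Step 15
Reactants: 20 (3aR,4R,5R,6Z,10E,11aR)-5-(tert-butyldimethylsilyloxy)-4-hydroxy-6,10-dimethyl-3-methylidene-3a,4,5,8,9,11a-hexahydrocyclodeca[b]furan-2(3H)-one
Product: 21 (3aS,4R,5R,6Z,10E,11aR)-5-(tert-butyldimethylsilyloxy)-6,10-dimethyl-3-methylidene-2-oxo-2,3,3a,4,5,8,9,11a-octahydrocyclodeca[b]furan-4-yl acetate
Conditions: Ac2O, pyridine, DMAP (cat.), CH2Cl2, 0 °C → rt
Reagents that add atoms: acetic anhydride, CC(=O)OC(C)=O
Why: DMAP-catalysed acetylation of the secondary C8 alcohol with retention, which also blocks translactonisation to O8.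

Step 16
Reactants: 21 (3aS,4R,5R,6Z,10E,11aR)-5-(tert-butyldimethylsilyloxy)-6,10-dimethyl-3-methylidene-2-oxo-2,3,3a,4,5,8,9,11a-octahydrocyclodeca[b]furan-4-yl acetate
Product: 22 (3aS,4R,5R,6Z,10E,11aR)-5-hydroxy-6,10-dimethyl-3-methylidene-2-oxo-2,3,3a,4,5,8,9,11a-octahydrocyclodeca[b]furan-4-yl acetate
Conditions: HF·pyridine, pyridine/THF, 0 °C → rt
Reagents that add atoms: none
Why: Fluoride cleavage of the secondary silyl ether under buffered acidic conditions, which avoid the base-promoted acetyl migration from O8 to O9 and spare the α-methylene lactone.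

Step 17
Reactants: 22 (3aS,4R,5R,6Z,10E,11aR)-5-hydroxy-6,10-dimethyl-3-methylidene-2-oxo-2,3,3a,4,5,8,9,11a-octahydrocyclodeca[b]furan-4-yl acetate; 23 (2Z)-2-methylbut-2-enoic acid (angelic acid)
Product: 25 (3aS,4R,5R,6Z,10E,11aR)-4-acetoxy-6,10-dimethyl-3-methylidene-2-oxo-2,3,3a,4,5,8,9,11a-octahydrocyclodeca[b]furan-5-yl (2Z)-2-methylbut-2-enoate, via mixed anhydride 24 (not isolated)
Conditions: 23, 2,4,6-trichlorobenzoyl chloride, Et3N, toluene, rt; then 22, toluene, 75 °C
Reagents that add atoms: none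
Why: Yamaguchi esterification through mixed anhydride 24, the established way to transfer the Z-configured angeloyl group to a hindered secondary alcohol without isomerisation to the tiglate, with retention at C9.

Compound list
1 | methyl (4S)-2,2-dimethyl-1,3-dioxolane-4-carboxylate | COC(=O)[C@@H]1COC(C)(C)O1 | starting material
2 | (4S)-N-methoxy-N,2,2-trimethyl-1,3-dioxolane-4-carboxamide | CON(C)C(=O)[C@@H]1COC(C)(C)O1 | intermediate
3 | 1-[(4S)-2,2-dimethyl-1,3-dioxolan-4-yl]ethan-1-one | CC(=O)[C@@H]1COC(C)(C)O1 | intermediate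
4 | 5-iodopent-1-yne | C#CCCCI | starting material
5 | (pent-4-yn-1-yl)triphenylphosphonium iodide | C#CCCC[P+](c1ccccc1)(c1ccccc1)c1ccccc1.[I-] | intermediate
6 | (pent-4-yn-1-ylidene)triphenylphosphorane | C#CCCC=P(c1ccccc1)(c1ccccc1)c1ccccc1 | intermediate (not isolated)
7 | (4R)-4-[(2Z)-hept-2-en-6-yn-2-yl]-2,2-dimethyl-1,3-dioxolane | C#CCC/C=C(/C)[C@@H]1COC(C)(C)O1 | intermediate
8 | (2R,3Z)-3-methyloct-3-en-7-yne-1,2-diol | C#CCC/C=C(/C)[C@@H](O)CO | intermediate
9 | (2R,3Z)-1,2-bis(tert-butyldimethylsilyloxy)-3-methyloct-3-en-7-yne | C#CCC/C=C(/C)[C@@H](O[Si](C)(C)C(C)(C)C)CO[Si](C)(C)C(C)(C)C | intermediate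
10 | [(1E,5Z,7R)-7,8-bis(tert-butyldimethylsilyloxy)-2,6-dimethylocta-1,5-dien-1-yl]dimethylalumane | C[Al](C)/C=C(\C)CC/C=C(/C)[C@@H](O[Si](C)(C)C(C)(C)C)CO[Si](C)(C)C(C)(C)C | intermediate (not isolated)
11 | (2E,6Z,8R)-8,9-bis(tert-butyldimethylsilyloxy)-3,7-dimethylnona-2,6-dien-1-ol | OC/C=C(\C)CC/C=C(/C)[C@@H](O[Si](C)(C)C(C)(C)C)CO[Si](C)(C)C(C)(C)C | intermediate
12 | (2E,6Z,8R)-8,9-bis(tert-butyldimethylsilyloxy)-3,7-dimethylnona-2,6-dienal | O=C/C=C(\C)CC/C=C(/C)[C@@H](O[Si](C)(C)C(C)(C)C)CO[Si](C)(C)C(C)(C)C | intermediate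
13 | (3S,4E,8Z,10R)-10,11-bis(tert-butyldimethylsilyloxy)-5,9-dimethylundeca-1,4,8-trien-3-ol | C=C[C@H](O)/C=C(\C)CC/C=C(/C)[C@@H](O[Si](C)(C)C(C)(C)C)CO[Si](C)(C)C(C)(C)C | intermediate
14 | 2-(bromomethyl)prop-2-enoic acid | C=C(CBr)C(=O)O | starting material
15 | (3S,4E,8Z,10R)-10,11-bis(tert-butyldimethylsilyloxy)-5,9-dimethylundeca-1,4,8-trien-3-yl 2-(bromomethyl)prop-2-enoate | C=C[C@H](OC(=O)C(=C)CBr)/C=C(\C)CC/C=C(/C)[C@@H](O[Si](C)(C)C(C)(C)C)CO[Si](C)(C)C(C)(C)C | intermediate
16 | (5R)-3-(bromomethyl)-5-[(1E,5Z,7R)-7,8-bis(tert-butyldimethylsilyloxy)-2,6-dimethylocta-1,5-dien-1-yl]furan-2(5H)-one | BrCC1=C[C@@H](/C=C(\C)CC/C=C(/C)[C@@H](O[Si](C)(C)C(C)(C)C)CO[Si](C)(C)C(C)(C)C)OC1=O | intermediate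
17 | (5R)-3-(bromomethyl)-5-[(1E,5Z,7R)-7-(tert-butyldimethylsilyloxy)-8-hydroxy-2,6-dimethylocta-1,5-dien-1-yl]furan-2(5H)-one | BrCC1=C[C@@H](/C=C(\C)CC/C=C(/C)[C@@H](O[Si](C)(C)C(C)(C)C)CO)OC1=O | intermediate
18 | (5R)-3-(bromomethyl)-5-[(1E,5Z,7R)-7-(tert-butyldimethylsilyloxy)-2,6-dimethyl-8-oxoocta-1,5-dien-1-yl]furan-2(5H)-one | BrCC1=C[C@@H](/C=C(\C)CC/C=C(/C)[C@@H](O[Si](C)(C)C(C)(C)C)C=O)OC1=O | intermediate
19 | dichloro{[(5R)-5-[(1E,5Z,7R)-7-(tert-butyldimethylsilyloxy)-2,6-dimethyl-8-oxoocta-1,5-dien-1-yl]-2-oxo-2,5-dihydrofuran-3-yl]methyl}chromium (trivalent chromium, solvent ligands omitted) | Cl[Cr](Cl)CC1=C[C@@H](/C=C(\C)CC/C=C(/C)[C@@H](O[Si](C)(C)C(C)(C)C)C=O)OC1=O | intermediate (not isolated)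
20 | (3aR,4R,5R,6Z,10E,11aR)-5-(tert-butyldimethylsilyloxy)-4-hydroxy-6,10-dimethyl-3-methylidene-3a,4,5,8,9,11a-hexahydrocyclodeca[b]furan-2(3H)-one | C=C1C(=O)O[C@@H]2/C=C(\C)CC/C=C(/C)[C@@H](O[Si](C)(C)C(C)(C)C)[C@H](O)[C@@H]12 | intermediate
21 | (3aS,4R,5R,6Z,10E,11aR)-5-(tert-butyldimethylsilyloxy)-6,10-dimethyl-3-methylidene-2-oxo-2,3,3a,4,5,8,9,11a-octahydrocyclodeca[b]furan-4-yl acetate | C=C1C(=O)O[C@@H]2/C=C(\C)CC/C=C(/C)[C@@H](O[Si](C)(C)C(C)(C)C)[C@H](OC(C)=O)[C@@H]12 | intermediate
22 | (3aS,4R,5R,6Z,10E,11aR)-5-hydroxy-6,10-dimethyl-3-methylidene-2-oxo-2,3,3a,4,5,8,9,11a-octahydrocyclodeca[b]furan-4-yl acetate | C=C1C(=O)O[C@@H]2/C=C(\C)CC/C=C(/C)[C@@H](O)[C@H](OC(C)=O)[C@@H]12 | intermediate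
23 | (2Z)-2-methylbut-2-enoic acid (angelic acid) | C/C=C(/C)C(=O)O | starting material
24 | (2Z)-2-methylbut-2-enoic 2,4,6-trichlorobenzoic anhydride | C/C=C(/C)C(=O)OC(=O)c1c(Cl)cc(Cl)cc1Cl | intermediate (not isolated)
25 | (3aS,4R,5R,6Z,10E,11aR)-4-acetoxy-6,10-dimethyl-3-methylidene-2-oxo-2,3,3a,4,5,8,9,11a-octahydrocyclodeca[b]furan-5-yl (2Z)-2-methylbut-2-enoate | C=C1C(=O)O[C@@H]2/C=C(\C)CC/C=C(/C)[C@@H](OC(=O)/C(C)=C\C)[C@H](OC(C)=O)[C@@H]12 | target

Total step count: 17. Longest linear sequence: 16 steps (steps 1, 2 and 4–17 from compound 1); step 3 is a one-step branch.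

Steps most likely to fail

Step 14. The process at risk is facial selection at the aldehyde: the Felkin preference of the α-silyloxy aldehyde opposes the chair-controlled delivery, so addition through an axial-chair or boat transition state may give the C8 epimer, on top of competing oligomerisation. The fallback sets the C8 configuration by substitution instead of by the cyclisation. Setting out from 18, the same chromium-mediated closure is run and the epimeric alcohol (3aR,4S,5R,6Z,10E,11aR)-5-(tert-butyldimethylsilyloxy)-4-hydroxy-6,10-dimethyl-3-methylidene-3a,4,5,8,9,11a-hexahydrocyclodeca[b]furan-2(3H)-one F1 is isolated. Mitsunobu reaction of this alcohol with acetic acid (PPh3, DIAD, toluene, 0 °C → rt) should install the acetate with inversion at C8, so the route is rejoined at 21 and step 15 is skipped.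

Step 11. The process at risk is interception of the ruthenium carbene by the allylic bromide, or its failure to engage the electron-poor 1,1-disubstituted acrylate, so that the vinyl group dimerises instead of closing the butenolide. The fallback builds the butenolide without metathesis, setting out from enal 12 and returning at 16.
- Zinc-mediated enantioselective addition of methyl propiolate (Me2Zn, the ProPhenol ligand enantiomer that adds to the Si face, toluene, 4 °C) should give methyl (4R,5E,9Z,11R)-11,12-bis(tert-butyldimethylsilyloxy)-4-hydroxy-6,10-dimethyldodeca-5,9-dien-2-ynoate F2.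
- Syn-hydrostannation (Bu3SnH, Pd(PPh3)4, zerovalent palladium, THF) places tin on the α-carbon trans to the carbinol chain, and lactonisation then gives (5R)-5-[(1E,5Z,7R)-7,8-bis(tert-butyldimethylsilyloxy)-2,6-dimethylocta-1,5-dien-1-yl]-3-(tributylstannyl)furan-2(5H)-one F3.
- Iododestannylation (I2, CH2Cl2, 0 °C) gives (5R)-5-[(1E,5Z,7R)-7,8-bis(tert-butyldimethylsilyloxy)-2,6-dimethylocta-1,5-dien-1-yl]-3-iodofuran-2(5H)-one F4.
- Stille coupling with (tributylstannyl)methanol (Pd(PPh3)4, dioxane, 80 °C) gives (5R)-5-[(1E,5Z,7R)-7,8-bis(tert-butyldimethylsilyloxy)-2,6-dimethylocta-1,5-dien-1-yl]-3-(hydroxymethyl)furan-2(5H)-one F5.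
- Appel bromination (CBr4, PPh3, CH2Cl2, 0 °C) then gives 16.

Step 17. The process at risk is slow acylation of the hindered allylic C9 alcohol, which leaves time for acetyl migration from O8 to O9 and for Z to E isomerisation of the activated angelate. The fallback builds the angelate double bond in place, setting out from 22 and returning at 25. Esterification of 22 with 2-[bis(2,2,2-trifluoroethoxy)phosphoryl]propanoic acid (DCC, DMAP cat., CH2Cl2, 0 °C) should give (3aS,4R,5R,6Z,10E,11aR)-4-acetoxy-6,10-dimethyl-3-methylidene-2-oxo-2,3,3a,4,5,8,9,11a-octahydrocyclodeca[b]furan-5-yl 2-[bis(2,2,2-trifluoroethoxy)phosphoryl]propanoate F6 (both epimers at the phosphonate carbon). Z-selective Still–Gennari olefination with acetaldehyde (KN(SiMe3)2, 18-crown-6, THF, −78 °C) then gives 25.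

Further compounds
F1 | step 14 | (3aR,4S,5R,6Z,10E,11aR)-5-(tert-butyldimethylsilyloxy)-4-hydroxy-6,10-dimethyl-3-methylidene-3a,4,5,8,9,11a-hexahydrocyclodeca[b]furan-2(3H)-one | C=C1C(=O)O[C@@H]2/C=C(\C)CC/C=C(/C)[C@@H](O[Si](C)(C)C(C)(C)C)[C@@H](O)[C@@H]12
F2 | step 11 | methyl (4R,5E,9Z,11R)-11,12-bis(tert-butyldimethylsilyloxy)-4-hydroxy-6,10-dimethyldodeca-5,9-dien-2-ynoate | COC(=O)C#C[C@H](O)/C=C(\C)CC/C=C(/C)[C@@H](O[Si](C)(C)C(C)(C)C)CO[Si](C)(C)C(C)(C)C
F3 | step 11 | (5R)-5-[(1E,5Z,7R)-7,8-bis(tert-butyldimethylsilyloxy)-2,6-dimethylocta-1,5-dien-1-yl]-3-(tributylstannyl)furan-2(5H)-one | CCCC[Sn](CCCC)(CCCC)C1=C[C@@H](/C=C(\C)CC/C=C(/C)[C@@H](O[Si](C)(C)C(C)(C)C)CO[Si](C)(C)C(C)(C)C)OC1=O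
F4 | step 11 | (5R)-5-[(1E,5Z,7R)-7,8-bis(tert-butyldimethylsilyloxy)-2,6-dimethylocta-1,5-dien-1-yl]-3-iodofuran-2(5H)-one | IC1=C[C@@H](/C=C(\C)CC/C=C(/C)[C@@H](O[Si](C)(C)C(C)(C)C)CO[Si](C)(C)C(C)(C)C)OC1=O
F5 | step 11 | (5R)-5-[(1E,5Z,7R)-7,8-bis(tert-butyldimethylsilyloxy)-2,6-dimethylocta-1,5-dien-1-yl]-3-(hydroxymethyl)furan-2(5H)-one | OCC1=C[C@@H](/C=C(\C)CC/C=C(/C)[C@@H](O[Si](C)(C)C(C)(C)C)CO[Si](C)(C)C(C)(C)C)OC1=O
F6 | step 17 | (3aS,4R,5R,6Z,10E,11aR)-4-acetoxy-6,10-dimethyl-3-methylidene-2-oxo-2,3,3a,4,5,8,9,11a-octahydrocyclodeca[b]furan-5-yl 2-[bis(2,2,2-trifluoroethoxy)phosphoryl]propanoate | C=C1C(=O)O[C@@H]2/C=C(\C)CC/C=C(/C)[C@@H](OC(=O)C(C)P(=O)(OCC(F)(F)F)OCC(F)(F)F)[C@H](OC(C)=O)[C@@H]12
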